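Ring B is cut at the C1–C2 bond. C1 is a benzylic, methyl-bearing methine attached to Cd of ring A, and C2 becomes an sp2 carbon if C2=C3 is kept as a cis alkene, so both ends can be carbon electrophiles: a secondary benzylic chloride and a (Z)-alkenyl bromide. A single nickel-catalysed reductive coupling under a chiral bis(oxazoline) ligand joins them, closes ring B as a 1,4-dihydronaphthalene and sets C1 from either chloride epimer. The precursor is the ring A benzoate with a 1-chloroethyl group on Cd and, on Cc, the C4 methine carrying the (Z)-2-bromovinyl arm and the C11–C16 chain; C4 and C11 arise from an Ireland–Claisen rearrangement, C15 from the chiral pool.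

Key step: step 20

Labels: ring A carbons are Ca (CO2Me), Cb (H), Cc (bears C4), Cd (bears C1), Ce (OH), Cf (OMe); ring B is C1 (methyl), C2, C3, C4; the side chain runs C11 (methyl), C12, C13, C14, C15 (methyl), C16 (CH2OH).
Ligand: L* = enantiopure, cis-fused 2,2'-(cyclopropane-1,1-diyl)bis(3a,8a-dihydro-8H-indeno[1,2-d]oxazole).
Assumption: L* is used as the enantiomer that delivers the drawn configuration at C1; one calibration run settles the choice.
Remark: the carbinol carbon made in step 6 (later C1) is racemic, so 19 to 30 are pairs of C1 epimers that are carried on together and converge in step 20. The C16 hydroxyl is carried as a benzyl ether so that one hydrogenation after the key step finishes the synthesis.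

Step 1
Reactants: 1 methyl 2,3-dihydroxybenzoate
Product: 2 methyl 5-bromo-2,3-dihydroxybenzoate
Conditions: Br2 (1.0 equiv), AcOH, 15 °C → rt
Reagents that add atoms: bromine, BrBr
Why: Electrophilic aromatic bromination should go to C5 (the future Cc), which is para to the 2-hydroxyl and the only free position that is neither ortho nor para to the deactivating ester.

Step 2
Reactants: 2 methyl 5-bromo-2,3-dihydroxybenzoate
Product: 4 methyl 5-bromo-2-methoxy-3-[(4-methoxybenzyl)oxy]benzoate, via 4-methoxybenzyl ether 3 (not isolated)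
Conditions: 4-methoxybenzyl chloride (1.05 equiv), K2CO3 (1.1 equiv), DMF, rt; then MeI (3 equiv), K2CO3 (2 equiv), 45 °C
Reagents that add atoms: 4-methoxybenzyl chloride, COc1ccc(CCl)cc1; iodomethane, CI
Why: Two Williamson etherifications in one pot: the 3-hydroxyl, which is not hydrogen-bonded to the ester carbonyl, is the more acidic and more nucleophilic phenol and is alkylated first, and the chelated 2-hydroxyl (the future Cf–OMe) is methylated in the more forcing second stage.

Step 3
Reactants: 4 methyl 5-bromo-2-methoxy-3-[(4-methoxybenzyl)oxy]benzoate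
Product: 5 methyl 5-bromo-3-hydroxy-2-methoxybenzoate
Conditions: CF3CO2H, anisole, CH2Cl2, 0 °C → rt
Reagents that add atoms: none
Why: Acidolysis of an aryl 4-methoxybenzyl ether, with the benzylic cation trapped by anisole, frees the Ce phenol while the methyl ether, the ester and the aryl bromide are inert.

Step 4
Reactants: 5 methyl 5-bromo-3-hydroxy-2-methoxybenzoate
Product: 6 methyl 5-bromo-4-formyl-3-hydroxy-2-methoxybenzoate
Conditions: MgCl2 (2 equiv), Et3N (4 equiv), (CH2O)n (6 equiv), MeCN, reflux; 1 M HCl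
Reagents that add atoms: paraformaldehyde (as formaldehyde), C=O
Why: Magnesium-mediated ortho-formylation of a phenol (Casnati–Skattebøl) delivers formaldehyde inside the magnesium phenoxide chelate, so the formyl group can only enter at Cd, the single free position ortho to the Ce oxygen.

Step 5
Reactants: 6 methyl 5-bromo-4-formyl-3-hydroxy-2-methoxybenzoate
Product: 7 methyl 3-(benzyloxy)-5-bromo-4-formyl-2-methoxybenzoate
Conditions: BnBr (1.3 equiv), K2CO3 (1.5 equiv), DMF, 40 °C
Reagents that add atoms: benzyl bromide, BrCc1ccccc1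
Why: Williamson etherification of the acidic salicylaldehyde-type phenol installs the benzyl group that stays on Ce until the last step.

Step 6
Reactants: 7 methyl 3-(benzyloxy)-5-bromo-4-formyl-2-methoxybenzoate
Product: 9 methyl 3-(benzyloxy)-5-bromo-4-[1-(tert-butyldimethylsilyloxy)ethyl]-2-methoxybenzoate (racemic), via bromomagnesium alkoxide 8 (not isolated)
Conditions: MeMgBr (1.15 equiv), THF, −78 °C; then t-BuMe2SiOTf (1.6 equiv), 2,6-lutidine (1 equiv), −78 → 0 °C
Reagents that add atoms: methylmagnesium bromide, C[Mg]Br; tert-butyldimethylsilyl trifluoromethanesulfonate, CC(C)(C)[Si](C)(C)OS(=O)(=O)C(F)(F)F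
Why: Grignard addition to the aldehyde, which is far faster than attack on the hindered aryl ester at low temperature, is followed by silylation of the alkoxide in the same flask; the new carbinol centre (later C1) forms as a racemate, which is acceptable because step 20 is expected to make both epimers converge.

Step 7
Reactants: 9 methyl 3-(benzyloxy)-5-bromo-4-[1-(tert-butyldimethylsilyloxy)ethyl]-2-methoxybenzoate
Product: 10 methyl 3-(benzyloxy)-5-(2-tert-butoxy-2-oxoethyl)-4-[1-(tert-butyldimethylsilyloxy)ethyl]-2-methoxybenzoate (racemic)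
Conditions: BrZnCH2CO2t-Bu (2 equiv), Pd2(dba)3 (2.5 mol%), XPhos (6 mol%), THF, 60 °C
Reagents that add atoms: (2-tert-butoxy-2-oxoethyl)zinc bromide, CC(C)(C)OC(=O)C[Zn]Br
Why: Palladium-catalysed Negishi-type coupling of a Reformatsky reagent with the aryl bromide (α-arylation of an acetate) places the future C4–C3 unit on Cc under neutral conditions that spare the methyl ester and both ethers.

Step 8
Reactants: 10 methyl 3-(benzyloxy)-5-(2-tert-butoxy-2-oxoethyl)-4-[1-(tert-butyldimethylsilyloxy)ethyl]-2-methoxybenzoate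
Product: 12 {3-(benzyloxy)-2-[1-(tert-butyldimethylsilyloxy)ethyl]-4-methoxy-5-(methoxycarbonyl)phenyl}acetic acid (racemic), via trimethylsilyl ester 11 (not isolated)
Conditions: Me3SiOTf (2.5 equiv), 2,6-lutidine (4 equiv), CH2Cl2, 0 °C; then pH 5 buffer, THF
Reagents that add atoms: none
Why: Silyl triflate-mediated cleavage of a tert-butyl ester (loss of isobutene, then hydrolysis of the silyl ester on work-up) is buffered by 2,6-lutidine and should leave the benzylic silyl ether, the benzyl ether and the methyl ester untouched.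

Step 9
Reactants: 13 (R)-3-bromo-2-methylpropan-1-ol
Product: 14 (R)-[(3-bromo-2-methylpropoxy)methyl]benzene
Conditions: benzyl 2,2,2-trichloroacetimidate (1.3 equiv), CF3SO3H (5 mol%), CH2Cl2–cyclohexane, 0 °C → rt
Reagents that add atoms: benzyl 2,2,2-trichloroacetimidate, ClC(Cl)(Cl)C(=N)OCc1ccccc1
Why: Acid-catalysed O-benzylation with a trichloroacetimidate avoids forming an alkoxide next to the primary bromide and does not touch the chiral-pool centre that becomes C15.

Step 10
Reactants: 14 (R)-[(3-bromo-2-methylpropoxy)methyl]benzene; 15 (E)-N-methoxy-N-methylbut-2-enamide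
Product: 17 (2E,6S)-7-(benzyloxy)-6-methylhept-2-en-4-one, via Grignard reagent 16 (not isolated)
Conditions: Mg, THF, 45 °C; then 15, THF, −20 → 0 °C; cold 1 M HCl
Reagents that add atoms: none
Why: Weinreb ketone synthesis: the Grignard reagent adds once to the N-methoxy-N-methylamide and the chelated tetrahedral adduct collapses to the enone only on acidic work-up, so neither over-addition nor conjugate addition is expected.

Step 11
Reactants: 17 (2E,6S)-7-(benzyloxy)-6-methylhept-2-en-4-one
Product: 18 (2E,4R,6S)-7-(benzyloxy)-6-methylhept-2-en-4-ol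
Conditions: (S)-1-methyl-3,3-diphenyltetrahydro-1H,3H-pyrrolo[1,2-c][1,3,2]oxazaborole (20 mol%), catecholborane (1.8 equiv), toluene, −78 °C
Reagents that add atoms: none
Why: Corey–Bakshi–Shibata reduction: with the propenyl group as the large and the CH2 chain as the small substituent, the (S)-oxazaborolidine should deliver hydride to the face that gives the (4R) carbinol (C13), the stereochemical source of C4 and C11.

Step 12
Reactants: 12 {3-(benzyloxy)-2-[1-(tert-butyldimethylsilyloxy)ethyl]-4-methoxy-5-(methoxycarbonyl)phenyl}acetic acid; 18 (2E,4R,6S)-7-(benzyloxy)-6-methylhept-2-en-4-ol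
Product: 19 (2E,4R,6S)-7-(benzyloxy)-6-methylhept-2-en-4-yl {3-(benzyloxy)-2-[1-(tert-butyldimethylsilyloxy)ethyl]-4-methoxy-5-(methoxycarbonyl)phenyl}acetate (both C1 epimers)
Conditions: EDC·HCl (1.5 equiv), DMAP (0.2 equiv), CH2Cl2, 0 °C → rt
Reagents that add atoms: none
Why: Carbodiimide (Steglich-type) esterification joins the arylacetic acid to the secondary allylic alcohol without touching the C13 centre.

Step 13
Reactants: 19 (2E,4R,6S)-7-(benzyloxy)-6-methylhept-2-en-4-yl {3-(benzyloxy)-2-[1-(tert-butyldimethylsilyloxy)ethyl]-4-methoxy-5-(methoxycarbonyl)phenyl}acetate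
Product: 22 (2S,3S,4E,7S)-8-(benzyloxy)-2-{3-(benzyloxy)-2-[1-(tert-butyldimethylsilyloxy)ethyl]-4-methoxy-5-(methoxycarbonyl)phenyl}-3,7-dimethyloct-4-enoic acid (both C1 epimers), via trimethylsilyl ketene acetal 20 (not isolated), via trimethylsilyl ester 21 (not isolated)
Conditions: KN(SiMe3)2 (1.5 equiv), THF–toluene, −78 °C; Me3SiCl (2.5 equiv, premixed with Et3N), −78 °C → rt; 1 M HCl, THF
Reagents that add atoms: none
Why: Ireland–Claisen rearrangement: the arylacetate should give the potassium enolate with the aryl group cis to O–K, and its silyl ketene acetal rearranges through a chair with the C14 chain equatorial, so the (4R) carbinol centre is relayed into (S)-C4 and (S)-C11 together with an (E)-C12=C13 alkene.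

Step 14
Reactants: 22 (2S,3S,4E,7S)-8-(benzyloxy)-2-{3-(benzyloxy)-2-[1-(tert-butyldimethylsilyloxy)ethyl]-4-methoxy-5-(methoxycarbonyl)phenyl}-3,7-dimethyloct-4-enoic acid
Product: 23 (2S,3S,7S)-8-(benzyloxy)-2-{3-(benzyloxy)-2-[1-(tert-butyldimethylsilyloxy)ethyl]-4-methoxy-5-(methoxycarbonyl)phenyl}-3,7-dimethyloctanoic acid (both C1 epimers)
Conditions: H2 (1 atm), 5% Pt/C, EtOAc, rt
Reagents that add atoms: none
Why: Heterogeneous hydrogenation on platinum saturates the disubstituted C12=C13 alkene, and because platinum is a poor hydrogenolysis catalyst both benzyl ethers and the benzylic silyl ether should remain.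

Step 15
Reactants: 23 (2S,3S,7S)-8-(benzyloxy)-2-{3-(benzyloxy)-2-[1-(tert-butyldimethylsilyloxy)ethyl]-4-methoxy-5-(methoxycarbonyl)phenyl}-3,7-dimethyloctanoic acid
Product: 24 methyl 3-(benzyloxy)-5-[(2S,3S,7S)-8-(benzyloxy)-1-hydroxy-3,7-dimethyloctan-2-yl]-4-[1-(tert-butyldimethylsilyloxy)ethyl]-2-methoxybenzoate (both C1 epimers)
Conditions: BH3·SMe2 (2.5 equiv), THF, 0 °C → rt; MeOH
Reagents that add atoms: none
Why: Borane reduction is chemoselective for the free carboxylic acid (via the acyloxyborane) over the aryl methyl ester, so only the C3 carboxyl is taken to the primary alcohol.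

Step 16
Reactants: 24 methyl 3-(benzyloxy)-5-[(2S,3S,7S)-8-(benzyloxy)-1-hydroxy-3,7-dimethyloctan-2-yl]-4-[1-(tert-butyldimethylsilyloxy)ethyl]-2-methoxybenzoate
Product: 25 methyl 3-(benzyloxy)-5-[(2S,3S,7S)-8-(benzyloxy)-3,7-dimethyl-1-oxooctan-2-yl]-4-[1-(tert-butyldimethylsilyloxy)ethyl]-2-methoxybenzoate (both C1 epimers)
Conditions: Dess–Martin periodinane (1.3 equiv), NaHCO3, CH2Cl2, 0 °C → rt
Reagents that add atoms: none
Why: Dess–Martin oxidation under buffered, non-basic conditions gives the α-aryl aldehyde without enolising the C4 centre.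

Step 17
Reactants: 25 methyl 3-(benzyloxy)-5-[(2S,3S,7S)-8-(benzyloxy)-3,7-dimethyl-1-oxooctan-2-yl]-4-[1-(tert-butyldimethylsilyloxy)ethyl]-2-methoxybenzoate; 26 (bromomethyl)triphenylphosphonium bromide
Product: 28 methyl 3-(benzyloxy)-5-[(1Z,3R,4S,8S)-9-(benzyloxy)-1-bromo-4,8-dimethylnon-1-en-3-yl]-4-[1-(tert-butyldimethylsilyloxy)ethyl]-2-methoxybenzoate (both C1 epimers), via (bromomethylene)triphenylphosphorane 27 (not isolated)
Conditions: 26 (1.6 equiv), KOt-Bu (1.5 equiv), THF, −78 °C; then 25, −78 → −40 °C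
Reagents that add atoms: none
Why: Wittig olefination with the non-stabilised bromo-ylide (Stork–Zhao type) proceeds through the kinetic cis-oxaphosphetane to the (Z)-alkenyl bromide, and the low temperature with base kept below the amount of phosphonium salt is meant to protect the C4 centre from enolisation.

Step 18
Reactants: 28 methyl 3-(benzyloxy)-5-[(1Z,3R,4S,8S)-9-(benzyloxy)-1-bromo-4,8-dimethylnon-1-en-3-yl]-4-[1-(tert-butyldimethylsilyloxy)ethyl]-2-methoxybenzoate
Product: 29 methyl 3-(benzyloxy)-5-[(1Z,3R,4S,8S)-9-(benzyloxy)-1-bromo-4,8-dimethylnon-1-en-3-yl]-4-(1-hydroxyethyl)-2-methoxybenzoate (both C1 epimers)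
Conditions: HF·pyridine, pyridine, THF, 0 °C → rt
Reagents that add atoms: none
Why: Fluoride-mediated desilylation frees the benzylic carbinol, and no other silyl group is present so no selectivity is required.

Step 19
Reactants: 29 methyl 3-(benzyloxy)-5-[(1Z,3R,4S,8S)-9-(benzyloxy)-1-bromo-4,8-dimethylnon-1-en-3-yl]-4-(1-hydroxyethyl)-2-methoxybenzoate
Product: 30 methyl 3-(benzyloxy)-5-[(1Z,3R,4S,8S)-9-(benzyloxy)-1-bromo-4,8-dimethylnon-1-en-3-yl]-4-(1-chloroethyl)-2-methoxybenzoate (both C1 epimers)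
Conditions: SOCl2 (1.5 equiv), CH2Cl2, 0 °C; used without chromatography
Reagents that add atoms: thionyl chloride, O=S(Cl)Cl
Why: Deoxychlorination of a secondary benzylic alcohol with thionyl chloride; the configuration at C1 is irrelevant, and the para ester tempers ionisation of the chloride.

Step 20
Reactants: 30 methyl 3-(benzyloxy)-5-[(1Z,3R,4S,8S)-9-(benzyloxy)-1-bromo-4,8-dimethylnon-1-en-3-yl]-4-(1-chloroethyl)-2-methoxybenzoate
Product: 31 methyl (5R,8R)-4-(benzyloxy)-8-[(2S,6S)-7-(benzyloxy)-6-methylheptan-2-yl]-3-methoxy-5-methyl-5,8-dihydronaphthalene-2-carboxylate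
Conditions: NiCl2(dme) (15 mol%), the appropriate enantiomer of L* (18 mol%), Mn powder (3 equiv), NaI (0.5 equiv), DMA (0.01 M), 0 °C → rt
Reagents that add atoms: none
Why: Proposed new method: zerovalent nickel, formed from NiCl2(dme) and Mn, should insert into the C2–Br bond with retention of the Z geometry, and a monovalent nickel species should abstract chlorine from C1 to give a benzylic radical that is captured at the alkenylnickel centre, after which the trivalent nickel species reductively eliminates the C1–C2 bond and Mn returns the metal to its low-valent state. The closest known reaction type is the intermolecular nickel-catalysed enantioselective reductive cross-coupling of alkenyl bromides with secondary benzylic chlorides, and the ring-forming variant is the untested part. Ring B closes as a six-membered carbocycle by reductive elimination from a seven-membered nickelacycle (Ni, C2, C3, C4, Cc, Cd, C1), a closure that only the Z alkene allows and that leaves C2=C3 in place as the 1,4-dihydronaphthalene. The new stereocentre C1 is set by the chiral bis(oxazoline)–nickel complex at the radical-capture and reductive-elimination stage, so both chloride epimers should converge on (R)-C1, trans to the C4 side chain. The step needs capture of the radical at nickel to outrun direct addition of the C1 radical to C3, β-hydride loss to a styrene and coupling between molecules; the stabilised, hindered benzylic radical (slow to add to an alkene), the alkenylnickel held next to C1 by the cis geometry and high dilution should secure this.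

Step 21
Reactants: 31 methyl (5R,8R)-4-(benzyloxy)-8-[(2S,6S)-7-(benzyloxy)-6-methylheptan-2-yl]-3-methoxy-5-methyl-5,8-dihydronaphthalene-2-carboxylate
Product: 32 methyl (5R,8S)-4-hydroxy-8-[(2S,6S)-7-hydroxy-6-methylheptan-2-yl]-3-methoxy-5-methyl-5,6,7,8-tetrahydronaphthalene-2-carboxylate (CNP0398293.1)
Conditions: H2 (1 atm), 10% Pd/C, EtOAc–MeOH, rt
Reagents that add atoms: none
Why: Catalytic hydrogenation saturates the cis C2=C3 alkene and hydrogenolyses both benzyl ethers in one operation; a fresh catalyst in hydrogen-saturated solvent is used so that the alkene is reduced before it can migrate towards C1 or C4.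

Compound list
1 | methyl 2,3-dihydroxybenzoate | COC(=O)c1cccc(O)c1O | starting material
2 | methyl 5-bromo-2,3-dihydroxybenzoate | COC(=O)c1cc(Br)cc(O)c1O | intermediate
3 | methyl 5-bromo-2-hydroxy-3-[(4-methoxybenzyl)oxy]benzoate | COC(=O)c1cc(Br)cc(OCc2ccc(OC)cc2)c1O | intermediate
4 | methyl 5-bromo-2-methoxy-3-[(4-methoxybenzyl)oxy]benzoate | COC(=O)c1cc(Br)cc(OCc2ccc(OC)cc2)c1OC | intermediate
5 | methyl 5-bromo-3-hydroxy-2-methoxybenzoate | COC(=O)c1cc(Br)cc(O)c1OC | intermediate
6 | methyl 5-bromo-4-formyl-3-hydroxy-2-methoxybenzoate | COC(=O)c1cc(Br)c(C=O)c(O)c1OC | intermediate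
7 | methyl 3-(benzyloxy)-5-bromo-4-formyl-2-methoxybenzoate | COC(=O)c1cc(Br)c(C=O)c(OCc2ccccc2)c1OC | intermediate
8 | bromomagnesium 1-[2-(benzyloxy)-6-bromo-3-methoxy-4-(methoxycarbonyl)phenyl]ethoxide (racemic) | COC(=O)c1cc(Br)c(C(C)O[Mg]Br)c(OCc2ccccc2)c1OC | intermediate
9 | methyl 3-(benzyloxy)-5-bromo-4-[1-(tert-butyldimethylsilyloxy)ethyl]-2-methoxybenzoate (racemic) | COC(=O)c1cc(Br)c(C(C)O[Si](C)(C)C(C)(C)C)c(OCc2ccccc2)c1OC | intermediate
10 | methyl 3-(benzyloxy)-5-(2-tert-butoxy-2-oxoethyl)-4-[1-(tert-butyldimethylsilyloxy)ethyl]-2-methoxybenzoate (racemic) | COC(=O)c1cc(CC(=O)OC(C)(C)C)c(C(C)O[Si](C)(C)C(C)(C)C)c(OCc2ccccc2)c1OC | intermediate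
11 | trimethylsilyl {3-(benzyloxy)-2-[1-(tert-butyldimethylsilyloxy)ethyl]-4-methoxy-5-(methoxycarbonyl)phenyl}acetate (racemic) | COC(=O)c1cc(CC(=O)O[Si](C)(C)C)c(C(C)O[Si](C)(C)C(C)(C)C)c(OCc2ccccc2)c1OC | intermediate
12 | {3-(benzyloxy)-2-[1-(tert-butyldimethylsilyloxy)ethyl]-4-methoxy-5-(methoxycarbonyl)phenyl}acetic acid (racemic) | COC(=O)c1cc(CC(=O)O)c(C(C)O[Si](C)(C)C(C)(C)C)c(OCc2ccccc2)c1OC | intermediate
13 | (R)-3-bromo-2-methylpropan-1-ol | OC[C@@H](C)CBr | starting material
14 | (R)-[(3-bromo-2-methylpropoxy)methyl]benzene | BrC[C@H](C)COCc1ccccc1 | intermediate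
15 | (E)-N-methoxy-N-methylbut-2-enamide | C/C=C/C(=O)N(C)OC | starting material
16 | (R)-[3-(benzyloxy)-2-methylpropyl]magnesium bromide | Br[Mg]C[C@H](C)COCc1ccccc1 | intermediate
17 | (2E,6S)-7-(benzyloxy)-6-methylhept-2-en-4-one | C/C=C/C(=O)C[C@H](C)COCc1ccccc1 | intermediate
18 | (2E,4R,6S)-7-(benzyloxy)-6-methylhept-2-en-4-ol | C/C=C/[C@H](O)C[C@H](C)COCc1ccccc1 | intermediate
19 | (2E,4R,6S)-7-(benzyloxy)-6-methylhept-2-en-4-yl {3-(benzyloxy)-2-[1-(tert-butyldimethylsilyloxy)ethyl]-4-methoxy-5-(methoxycarbonyl)phenyl}acetate (both C1 epimers) | COC(=O)c1cc(CC(=O)O[C@@H](/C=C/C)C[C@H](C)COCc2ccccc2)c(C(C)O[Si](C)(C)C(C)(C)C)c(OCc2ccccc2)c1OC | intermediate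
20 | (Z)-trimethylsilyl ketene acetal of 19, aryl cis to OSiMe3 (both C1 epimers) | COC(=O)c1cc(/C=C(\O[Si](C)(C)C)O[C@@H](/C=C/C)C[C@H](C)COCc2ccccc2)c(C(C)O[Si](C)(C)C(C)(C)C)c(OCc2ccccc2)c1OC | intermediate
21 | trimethylsilyl (2S,3S,4E,7S)-8-(benzyloxy)-2-{3-(benzyloxy)-2-[1-(tert-butyldimethylsilyloxy)ethyl]-4-methoxy-5-(methoxycarbonyl)phenyl}-3,7-dimethyloct-4-enoate (both C1 epimers) | COC(=O)c1cc([C@@H](C(=O)O[Si](C)(C)C)[C@@H](C)/C=C/C[C@H](C)COCc2ccccc2)c(C(C)O[Si](C)(C)C(C)(C)C)c(OCc2ccccc2)c1OC | intermediate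
22 | (2S,3S,4E,7S)-8-(benzyloxy)-2-{3-(benzyloxy)-2-[1-(tert-butyldimethylsilyloxy)ethyl]-4-methoxy-5-(methoxycarbonyl)phenyl}-3,7-dimethyloct-4-enoic acid (both C1 epimers) | COC(=O)c1cc([C@@H](C(=O)O)[C@@H](C)/C=C/C[C@H](C)COCc2ccccc2)c(C(C)O[Si](C)(C)C(C)(C)C)c(OCc2ccccc2)c1OC | intermediate
23 | (2S,3S,7S)-8-(benzyloxy)-2-{3-(benzyloxy)-2-[1-(tert-butyldimethylsilyloxy)ethyl]-4-methoxy-5-(methoxycarbonyl)phenyl}-3,7-dimethyloctanoic acid (both C1 epimers) | COC(=O)c1cc([C@@H](C(=O)O)[C@@H](C)CCC[C@H](C)COCc2ccccc2)c(C(C)O[Si](C)(C)C(C)(C)C)c(OCc2ccccc2)c1OC | intermediate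
24 | methyl 3-(benzyloxy)-5-[(2S,3S,7S)-8-(benzyloxy)-1-hydroxy-3,7-dimethyloctan-2-yl]-4-[1-(tert-butyldimethylsilyloxy)ethyl]-2-methoxybenzoate (both C1 epimers) | COC(=O)c1cc([C@@H](CO)[C@@H](C)CCC[C@H](C)COCc2ccccc2)c(C(C)O[Si](C)(C)C(C)(C)C)c(OCc2ccccc2)c1OC | intermediate
25 | methyl 3-(benzyloxy)-5-[(2S,3S,7S)-8-(benzyloxy)-3,7-dimethyl-1-oxooctan-2-yl]-4-[1-(tert-butyldimethylsilyloxy)ethyl]-2-methoxybenzoate (both C1 epimers) | COC(=O)c1cc([C@@H](C=O)[C@@H](C)CCC[C@H](C)COCc2ccccc2)c(C(C)O[Si](C)(C)C(C)(C)C)c(OCc2ccccc2)c1OC | intermediate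
26 | (bromomethyl)triphenylphosphonium bromide | [Br-].BrC[P+](c1ccccc1)(c1ccccc1)c1ccccc1 | starting material
27 | (bromomethylene)triphenylphosphorane | BrC=P(c1ccccc1)(c1ccccc1)c1ccccc1 | intermediate
28 | methyl 3-(benzyloxy)-5-[(1Z,3R,4S,8S)-9-(benzyloxy)-1-bromo-4,8-dimethylnon-1-en-3-yl]-4-[1-(tert-butyldimethylsilyloxy)ethyl]-2-methoxybenzoate (both C1 epimers) | COC(=O)c1cc([C@@H](/C=C\Br)[C@@H](C)CCC[C@H](C)COCc2ccccc2)c(C(C)O[Si](C)(C)C(C)(C)C)c(OCc2ccccc2)c1OC | intermediate
29 | methyl 3-(benzyloxy)-5-[(1Z,3R,4S,8S)-9-(benzyloxy)-1-bromo-4,8-dimethylnon-1-en-3-yl]-4-(1-hydroxyethyl)-2-methoxybenzoate (both C1 epimers) | COC(=O)c1cc([C@@H](/C=C\Br)[C@@H](C)CCC[C@H](C)COCc2ccccc2)c(C(C)O)c(OCc2ccccc2)c1OC | intermediate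
30 | methyl 3-(benzyloxy)-5-[(1Z,3R,4S,8S)-9-(benzyloxy)-1-bromo-4,8-dimethylnon-1-en-3-yl]-4-(1-chloroethyl)-2-methoxybenzoate (both C1 epimers) | COC(=O)c1cc([C@@H](/C=C\Br)[C@@H](C)CCC[C@H](C)COCc2ccccc2)c(C(C)Cl)c(OCc2ccccc2)c1OC | intermediate
31 | methyl (5R,8R)-4-(benzyloxy)-8-[(2S,6S)-7-(benzyloxy)-6-methylheptan-2-yl]-3-methoxy-5-methyl-5,8-dihydronaphthalene-2-carboxylate | COC(=O)c1cc2c(c(OCc3ccccc3)c1OC)[C@H](C)C=C[C@H]2[C@@H](C)CCC[C@H](C)COCc1ccccc1 | intermediate
32 | methyl (5R,8S)-4-hydroxy-8-[(2S,6S)-7-hydroxy-6-methylheptan-2-yl]-3-methoxy-5-methyl-5,6,7,8-tetrahydronaphthalene-2-carboxylate | COC(=O)c1cc2c(c(O)c1OC)[C@H](C)CC[C@H]2[C@@H](C)CCC[C@H](C)CO | target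

Total step count: 21. Longest linear sequence: 18 steps (steps 1–8 and 12–21); the alcohol fragment takes 3 steps (9–11).

Steps most likely to fail

Step 20. The benzylic radical may add directly to C3 and close a five-membered ring, the benzylic nickel species may lose a β-hydrogen to give a styrene, coupling may occur between molecules, or the C4 centre may override the ligand in fixing C1. The fallback sets out from 28 and returns at 31, using only known reaction types. Pd(PPh3)4-catalysed hydrodebromination of 28 with Bu3SnH would give the terminal alkene F1. HF·pyridine would then free the benzylic carbinol F2, and SOCl2 would convert it into the benzylic chloride F3 (both epimers). The documented intermolecular coupling (NiCl2(dme), the appropriate enantiomer of L*, Mn powder, NaI, DMA) of F3 with (E)-1-bromoprop-1-ene would make the C1–C2 bond under catalyst control and give the diene F4. Ring-closing metathesis of F4 with the second-generation Grubbs catalyst RuCl2(=CHPh)(H2IMes)(PCy3) in CH2Cl2 would close ring B at C2=C3 with loss of propene and deliver 31.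

Step 17. The basic ylide may enolise the α-aryl aldehyde and epimerise C4, addition to the hindered carbonyl may be slow, and Z selectivity may erode. The fallback sets out from 25 and returns at 28. CBr4 and PPh3 with 2,6-lutidine in CH2Cl2 at 0 °C, a non-basic olefination, would give the 1,1-dibromoalkene F5. Pd(PPh3)4-catalysed hydrogenolysis of F5 with Bu3SnH removes the bromine trans to the C4 substituent selectively and would leave the (Z)-alkenyl bromide 28.

Step 4. Formylation at a position flanked by bromine on an electron-poor phenol may stall or stop at the hydroxymethyl stage. The fallback sets out from 5 and returns at 7. O-Allylation of 5 (allyl bromide, K2CO3, DMF) would give the allyl ether F6. Aromatic Claisen rearrangement of F6 (N,N-diethylaniline, 190 °C) can only deliver the allyl group to Cd and would give the allylphenol F7. Benzylation (BnBr, K2CO3) would give the benzyl ether F8, and PdCl2(MeCN)2 in toluene would move the double bond into conjugation to give the (E)-propenyl arene F9. Ozonolysis of F9 (O3, CH2Cl2–MeOH, −78 °C; Me2S) would give the aldehyde 7.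

Further compounds
F1 | step 20 | methyl 3-(benzyloxy)-5-[(3S,4S,8S)-9-(benzyloxy)-4,8-dimethylnon-1-en-3-yl]-4-[1-(tert-butyldimethylsilyloxy)ethyl]-2-methoxybenzoate (both C1 epimers) | COC(=O)c1cc([C@@H](C=C)[C@@H](C)CCC[C@H](C)COCc2ccccc2)c(C(C)O[Si](C)(C)C(C)(C)C)c(OCc2ccccc2)c1OC
F2 | step 20 | methyl 3-(benzyloxy)-5-[(3S,4S,8S)-9-(benzyloxy)-4,8-dimethylnon-1-en-3-yl]-4-(1-hydroxyethyl)-2-methoxybenzoate (both C1 epimers) | COC(=O)c1cc([C@@H](C=C)[C@@H](C)CCC[C@H](C)COCc2ccccc2)c(C(C)O)c(OCc2ccccc2)c1OC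
F3 | step 20 | methyl 3-(benzyloxy)-5-[(3S,4S,8S)-9-(benzyloxy)-4,8-dimethylnon-1-en-3-yl]-4-(1-chloroethyl)-2-methoxybenzoate (both C1 epimers) | COC(=O)c1cc([C@@H](C=C)[C@@H](C)CCC[C@H](C)COCc2ccccc2)c(C(C)Cl)c(OCc2ccccc2)c1OC
F4 | step 20 | methyl 3-(benzyloxy)-5-[(3S,4S,8S)-9-(benzyloxy)-4,8-dimethylnon-1-en-3-yl]-2-methoxy-4-[(2R,3E)-pent-3-en-2-yl]benzoate | COC(=O)c1cc([C@@H](C=C)[C@@H](C)CCC[C@H](C)COCc2ccccc2)c([C@H](C)/C=C/C)c(OCc2ccccc2)c1OC
F5 | step 17 | methyl 3-(benzyloxy)-5-[(3R,4S,8S)-9-(benzyloxy)-1,1-dibromo-4,8-dimethylnon-1-en-3-yl]-4-[1-(tert-butyldimethylsilyloxy)ethyl]-2-methoxybenzoate (both C1 epimers) | COC(=O)c1cc([C@@H](C=C(Br)Br)[C@@H](C)CCC[C@H](C)COCc2ccccc2)c(C(C)O[Si](C)(C)C(C)(C)C)c(OCc2ccccc2)c1OC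
F6 | step 4 | methyl 3-(allyloxy)-5-bromo-2-methoxybenzoate | COC(=O)c1cc(Br)cc(OCC=C)c1OC
F7 | step 4 | methyl 4-allyl-5-bromo-3-hydroxy-2-methoxybenzoate | COC(=O)c1cc(Br)c(CC=C)c(O)c1OC
F8 | step 4 | methyl 4-allyl-3-(benzyloxy)-5-bromo-2-methoxybenzoate | COC(=O)c1cc(Br)c(CC=C)c(OCc2ccccc2)c1OC
F9 | step 4 | methyl 3-(benzyloxy)-5-bromo-2-methoxy-4-[(E)-prop-1-en-1-yl]benzoate | COC(=O)c1cc(Br)c(/C=C/C)c(OCc2ccccc2)c1OC
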